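The runs stem from a simulated flask on assumed constants; scatter was added.

If added ligand takes free catalyst one to one and tightly, your quick number can start from the ligand and catalyst charges, and your hunch that less ligand frees more catalyst can be reckoned from both ends.

| flask | solid substrate | reagent | free catalyst | added ligand | remark | time |
|---|---|---|---|---|---|---|
| spring | 0.80 M | 2.4 M | 0.40 mM (in portions, 3) | 2 mM | run made earlier; portions every 80 min |  |
| flask | 0.80 M | 2.40 M | 0.40 mM (in portions, 3) | 1.0 mM | the portions of free catalyst follow each other after 80 min, the first at the start | 4.0 d |

spring run (percent of the solid substrate charged)

| time / h | product / % | solid substrate / % |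
|---|---|---|
| 3.00 | 0 | 92 |
| 6.00 | 2 | 86 |
| 8.00 | 0 | 80 |
| 12.0 | 0 | 73 |
| 15.0 | 1 | 72 |
| 20.0 | 1 | 65 |

(scatter of a reading: 2 percentage points)

- solid substrate is a solid; its amount is given per volume of the solution
- on the list of suspects stand: reagent + catalyst intermediate A <-> catalyst intermediate B; catalyst intermediate B <-> catalyst intermediate C; catalyst intermediate C -> free catalyst + product; free catalyst + added ligand <-> idle complex; starting material + free catalyst <-> catalyst intermediate A; solid substrate <-> starting material
- at the start none of the solid substrate is in solution
- starting material means what is dissolved; the solid is not counted in it
- no earlier run changes the charge of added ligand; that part of a forecast is a guess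

1. the product in the flask at 4.0 d, as a percentage of the solid substrate charged
2. the solid substrate in the flask at 4.0 d, as a percentage of the solid substrate charged (only what is still solid)
3. the starting material in the flask at 4.0 d, as a percentage of the solid substrate charged

1. I carry the ligand cover, the added ligand charged over the whole catalyst charged: 2.50 in this flask and 5.00 in the spring run.

2. At the upper end, with cover above one, the ligand can hold the catalyst and keep a fraction, one minus the inverse of the cover, of its own charge: 60.0 % in this flask.

3. With tight binding and the same catalyst charge in both, free catalyst then goes inversely with the ligand left over, so I expect this flask to have 2.67 times the free catalyst of the spring run.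

4. At the lower end, with cover below one, the ligand is the limiting reagent of the binding, and the cover is the share of catalyst held. The two ends join at a cover of one.

5. The spring run reads 1 % product at 20.0 h against a scatter of 2 percentage points, so I stop at the factor and give no product figure of my own.

6. The forecast gives 12 % product, 40 % solid substrate and 48 % starting material. Its ground for the catalyst is this: “Free ligand falls from about 1.6 to 0.6 mM, so free catalyst rises about 2.7-fold, if binding is tight.” It goes on to a product figure, and there we differ.

    reagent + catalyst intermediate A ⇌ catalyst intermediate B (K = 0.390 M⁻¹, k = 0.0220 M⁻¹ s⁻¹)
    catalyst intermediate B ⇌ catalyst intermediate C (K = 1.60, k = 0.280 s⁻¹)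
    catalyst intermediate C → free catalyst + product (k = 0.0530 s⁻¹)
    free catalyst + added ligand ⇌ idle complex, settled at all times (K = 75000 M⁻¹)
    starting material + free catalyst ⇌ catalyst intermediate A (K = 0.750 M⁻¹, k = 0.120 M⁻¹ s⁻¹)
    solid substrate ⇌ starting material, rate k6*(cs6 - [starting material]) while solid is left; crystals form when [starting material] > cs6 (solubility = 0.340 M, k = 2.10 × 10⁻⁵ s⁻¹)

The flask gives 1.91 % product, 55.9 % solid substrate and 42.2 % starting material, so its product lies 10 points under the forecast. In this flask at 4.00 d the idle complex holds 97.0 % of the catalyst, and 61.2 % of the added ligand remains, against the 60.0 % reckoned from the cover. The neighbouring flask with 0.0016 M of free catalyst has a cover of 0.625, below one, so I reckon that share of its catalyst held. At 4.00 d that neighbouring flask shows 60.9 % of its catalyst as idle complex, 31.7 % as free catalyst and 74.4 % product.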